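**Retrosynthetic overview**
- Feature used: the quaternary C4 (CMe2) sits next to the oxygen-bearing C3, the retron of an epoxide-derived tertiary radical, and the spiro C10–C9 bond ends on the carbon beta to the C7 lactone carbonyl. One radical chain can therefore make C4–C5 (ring C) and C10–C9 (ring B).
- Endgame: C1 ketone from its silyl ether; C15–C17 acrylic acid from a C13 acetyl group by enol triflate carbonylation; C13 acetyl from the C13 ketone; ring D from C3–OH and C6–OH.
- Key disconnection: spirolactone 21 from epoxy dienyl ester 19 by a titanocene epoxide-opening cascade.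
- 19 from ring A acid 17 (from 1,4-dioxaspiro[4.5]decan-7-one) and allylic alcohol 12. In 12, C1 is set by asymmetric ynone reduction, the C5=C10 geometry by hydroxyl-directed trans-hydrostannation, and C3 later by Shi epoxidation.
- Ring order: A (bought) → C and B (step 12) → D (step 14).

Key step: step 12

Numbering and abbreviations: ent-kaurane numbers are used (C1 ketone, C2 CH2, C3 OCH, C4 CMe2, C5 CH, C6 OCH2, C7 lactone C=O, C8, C9, spiro C10, C11, C12, C13, C14, C15–C17 acrylic acid, C20 lactone OCH2; ring A cyclohexane, ring B lactone, ring C cyclohexanone, ring D tetrahydrofuran); TBS = tert-butyldimethylsilyl, Tf = trifluoromethanesulfonyl.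
Remark on C1: C1 is carried as the (R)-silyl ether, trans to the C3 oxygen. It is then axial in the chair of step 12 and equatorial in the bridged ether of step 14; the C1 epimer would sit syn-pentane to C11 in step 12 and under the ether bridge in step 14.
Assumption: the D-fructose-derived ketone is taken to give the (3R)-epoxide, as the spiro transition-state model predicts; otherwise its enantiomer would be used.

Step 1
Reactants: 1 4-methylpent-3-enoic acid
Product: 3 N-methoxy-N,4-dimethylpent-3-enamide, via acyl imidazole 2 (not isolated)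
Conditions: 1,1'-carbonyldiimidazole, CH2Cl2, 0 °C to rt; then MeNH(OMe)·HCl, rt
Reagents that add atoms: N,O-dimethylhydroxylamine hydrochloride, CNOC.Cl
Why: Weinreb amide formation through the acyl imidazole is mild enough to leave the beta,gamma double bond out of conjugation, and no stereocentre is formed.

Step 2
Reactants: 3 N-methoxy-N,4-dimethylpent-3-enamide; 4 tert-butyldimethyl(prop-2-yn-1-yloxy)silane
Product: 7 1-[(tert-butyldimethylsilyl)oxy]-7-methyloct-6-en-2-yn-4-one, via lithium acetylide 5 (not isolated), via tetrahedral adduct 6 (not isolated)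
Conditions: 4, n-BuLi, THF, −78 °C; then 3, −78 to −20 °C; aq. NH4Cl, 0 °C
Reagents that add atoms: none
Why: Weinreb ketone synthesis, in which the chelated tetrahedral adduct stops at the ketone stage and releases the ynone only on the cold, weakly acidic quench, so the doubly activated C2 methylene should not isomerise.

Step 3
Reactants: 7 1-[(tert-butyldimethylsilyl)oxy]-7-methyloct-6-en-2-yn-4-one
Product: 8 (4R)-1-[(tert-butyldimethylsilyl)oxy]-7-methyloct-6-en-2-yn-4-ol
Conditions: Ru[(R,R)-TsDPEN](p-cymene) (2 mol%), i-PrOH, rt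
Reagents that add atoms: none
Why: Noyori asymmetric transfer hydrogenation of an alkynyl ketone, in which the alkyne takes the place of the aryl group in the hydride-transfer transition state, so that the (R,R)-ligand should give the (R)-carbinol that becomes C1.

Step 4
Reactants: 8 (4R)-1-[(tert-butyldimethylsilyl)oxy]-7-methyloct-6-en-2-yn-4-ol
Product: 9 (2Z,4R)-1-[(tert-butyldimethylsilyl)oxy]-7-methyl-3-(tributylstannyl)octa-2,6-dien-4-ol
Conditions: [Cp*RuCl]4 (2 mol%), Bu3SnH, CH2Cl2, rt
Reagents that add atoms: tributyltin hydride, CCCC[SnH](CCCC)CCCC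
Why: hydroxyl-directed ruthenium-catalysed trans-hydrostannation puts tin on the alkyne carbon next to the free carbinol (C10) and hydrogen on C5 anti to it, which fixes the C5=C10 geometry (C6 cis to the position that later carries C20) without a regioisomer problem.

Step 5
Reactants: 9 (2Z,4R)-1-[(tert-butyldimethylsilyl)oxy]-7-methyl-3-(tributylstannyl)octa-2,6-dien-4-ol
Product: 10 tributyl[(2Z,4R)-1,4-bis[(tert-butyldimethylsilyl)oxy]-7-methylocta-2,6-dien-3-yl]stannane
Conditions: TBSOTf, 2,6-lutidine, CH2Cl2, −78 °C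
Reagents that add atoms: tert-butyldimethylsilyl trifluoromethanesulfonate, CC(C)(C)[Si](C)(C)OS(=O)(=O)C(F)(F)F
Why: silyl triflate silylation of the hindered secondary alcohol under lutidine buffering should leave the acid-sensitive alkenylstannane intact and removes the hydroxyl group before iodine is used.

Step 6
Reactants: 10 tributyl[(2Z,4R)-1,4-bis[(tert-butyldimethylsilyl)oxy]-7-methylocta-2,6-dien-3-yl]stannane
Product: 11 (2Z,4R)-1,4-bis[(tert-butyldimethylsilyl)oxy]-3-iodo-7-methylocta-2,6-diene
Conditions: I2, CH2Cl2, 0 °C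
Reagents that add atoms: iodine, II
Why: iododestannylation of an alkenylstannane is fast and proceeds with retention of alkene geometry, well ahead of any reaction of iodine with the C3=C4 alkene.

Step 7
Reactants: 11 (2Z,4R)-1,4-bis[(tert-butyldimethylsilyl)oxy]-3-iodo-7-methylocta-2,6-diene
Product: 12 (2E)-4-[(tert-butyldimethylsilyl)oxy]-2-[(1R)-1-[(tert-butyldimethylsilyl)oxy]-4-methylpent-3-en-1-yl]but-2-en-1-ol
Conditions: Bu3SnCH2OH, Pd(PPh3)4 (10 mol%), 1,4-dioxane, 90 °C
Reagents that add atoms: (tributylstannyl)methanol, OC[Sn](CCCC)(CCCC)CCCC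
Why: Stille hydroxymethylation transfers the alpha-oxygenated CH2OH group in preference to butyl with retention of geometry, so C20 enters cis to C6 and no alkenyllithium, which would be prone to silyl migration from the cis C6 silyl ether, is needed.

Step 8
Reactants: 13 1,4-dioxaspiro[4.5]decan-7-one
Product: 15 1,4-dioxaspiro[4.5]dec-7-en-7-yl trifluoromethanesulfonate, via lithium enolate 14 (not isolated)
Conditions: LiN(i-Pr)2, THF, −78 °C; then PhNTf2, −78 °C to rt
Reagents that add atoms: N-phenylbis(trifluoromethanesulfonimide), O=S(=O)(N(c1ccccc1)S(=O)(=O)C(F)(F)F)C(F)(F)F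
Why: kinetic enolate formation and O-triflation, in which the base should remove a proton from the future C9 and not from C14, which lies between the carbonyl and the ketal carbon, is more hindered and would lead to beta-elimination of a ketal oxygen.

Step 9
Reactants: 15 1,4-dioxaspiro[4.5]dec-7-en-7-yl trifluoromethanesulfonate
Product: 17 1,4-dioxaspiro[4.5]dec-7-ene-7-carboxylic acid, via mixed anhydride 16 (not isolated)
Conditions: Pd(OAc)2 (5 mol%), PPh3 (10 mol%), KOAc, CO (1 atm), DMF, 50 °C; then H2O, pH 4 buffer, 0 °C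
Reagents that add atoms: carbon monoxide, [C-]#[O+]; water, O
Why: palladium-catalysed hydroxycarbonylation of an enol triflate, in which acetate intercepts the acylpalladium intermediate as a mixed anhydride that is hydrolysed on work-up, gives the conjugated acid (C7 on C8=C9) directly.

Step 10
Reactants: 12 (2E)-4-[(tert-butyldimethylsilyl)oxy]-2-[(1R)-1-[(tert-butyldimethylsilyl)oxy]-4-methylpent-3-en-1-yl]but-2-en-1-ol; 17 1,4-dioxaspiro[4.5]dec-7-ene-7-carboxylic acid
Product: 18 (2E)-4-(TBSO)-2-[(1R)-1-(TBSO)-4-methylpent-3-en-1-yl]but-2-en-1-yl 1,4-dioxaspiro[4.5]dec-7-ene-7-carboxylate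
Conditions: EDC·HCl, DMAP, CH2Cl2, 0 °C to rt
Reagents that add atoms: none
Why: Steglich-type carbodiimide esterification of the only free hydroxyl group, the primary allylic C20–OH, under conditions that should not move the C8=C9 double bond.

Step 11
Reactants: 18 (2E)-4-(TBSO)-2-[(1R)-1-(TBSO)-4-methylpent-3-en-1-yl]but-2-en-1-yl 1,4-dioxaspiro[4.5]dec-7-ene-7-carboxylate
Product: 19 (2E)-4-(TBSO)-2-[(1R)-1-(TBSO)-2-[(2R)-3,3-dimethyloxiran-2-yl]ethyl]but-2-en-1-yl 1,4-dioxaspiro[4.5]dec-7-ene-7-carboxylate
Conditions: D-fructose-derived Shi ketone (30 mol%), Oxone (2KHSO5·KHSO4·K2SO4), K2CO3, Bu4NHSO4, MeCN–dimethoxymethane–aq. Na2B4O7 buffer (pH 10.5), 0 °C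
Reagents that add atoms: potassium peroxymonosulfate, OOS(=O)(=O)[O-].[K+]
Why: Shi epoxidation, in which the electrophilic dioxirane should attack only the electron-rich C3=C4 alkene (C5=C10 carries three allylic oxygens and C8=C9 is an enoate) and the spiro transition state should give the (3R)-epoxide.

Step 12
Reactants: 19 (2E)-4-(TBSO)-2-[(1R)-1-(TBSO)-2-[(2R)-3,3-dimethyloxiran-2-yl]ethyl]but-2-en-1-yl 1,4-dioxaspiro[4.5]dec-7-ene-7-carboxylate
Product: 21 (1R,3R,5R,8S,9R,10S)-spirolactone (rings A B C; C7–O–C20 lactone; C3–OH; C1–OTBS; C6–OTBS; C13 ethylene ketal), via titanium enolate 20 (not isolated)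
Conditions: Cp2TiCl2 (0.3 equiv), Mn dust (4 equiv), 2,4,6-collidine hydrochloride (3 equiv), THF (0.005 M), 40 °C, 19 added over 10 h
Reagents that add atoms: none
Why: Proposed new method: Cp2TiCl (trivalent titanium, from Cp2TiCl2 and Mn) opens the C3–C4 epoxide to the tertiary C4 radical with C3–O intact, this radical closes ring C by 6-endo-trig attack on C5, the tertiary C10 radical so formed closes ring B by 6-endo-trig attack on C9 of the tethered enoate, and a second Cp2TiCl reduces the C8 radical to a titanium enolate that collidinium chloride protonates. The closest known reactions are titanocene cyclisations of epoxygeranyl esters and additions of epoxide-derived radicals to acrylates, but closure of a quaternary–tertiary bond through an ester tether is untested, the ester has to react through its minor s-cis rotamer, and the low stationary concentration of Cp2TiCl is meant to keep hydrogen abstraction from the C10 radical slower than this closure. Both closures need the endo mode, which the substrate secures because the proximal alkene carbons C10 and C8 are fully substituted and the attacked carbons C5 and C9 lead to a tertiary and to an ester-stabilised radical, so both additions are also polarity matched. C5 is set by a chair transition state with the C3 titanoxy group and C6 equatorial and the C1 silyloxy group axial, which puts C6 cis to the C3 oxygen. C10 is set by attack of C9 on the face opposite the axial C4 methyl group, so that C9 becomes equatorial and trans to C6, and C9 is set by the enoate face that turns its hydrogen under ring C and C11 towards the C1 side, whose equatorial position is a hydrogen, away from the equatorial C6 substituent of C5. C8 is set by kinetic protonation of the enolate on the face of the C9 hydrogen, anti to the quaternary C10, which should give the cis A/B fusion.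

Step 13
Reactants: 21 (1R,3R,5R,8S,9R,10S)-spirolactone
Product: 22 keto diol (as 21 but C13 ketone and free C6–OH; C1–OTBS kept)
Conditions: 1 M aq. HCl, THF, rt
Reagents that add atoms: water, O
Why: acid hydrolysis should remove the dioxolane and the primary C6 silyl ether in one operation, while the secondary C1 silyl ether flanked by the quaternary C10 is cleaved far more slowly.

Step 14
Reactants: 22 keto diol
Product: 24 tetracyclic ether (ring D closed by C3–O–C6; C13 ketone; C1–OTBS), via C6 triflate 23 (not isolated)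
Conditions: Tf2O (1.05 equiv), 2,6-di-tert-butyl-4-methylpyridine, CH2Cl2, −78 °C to rt
Reagents that add atoms: none
Why: the primary C6 alcohol should be triflated selectively at −78 °C and the cis C3 hydroxyl then displaces the triflate (5-exo-tet Williamson-type etherification) once ring C flips to the chair with C3–O and C6 axial, in which the trans C1 silyl ether is equatorial; C3 and C5 are not touched, so ring D keeps the configuration set in step 12.

Step 15
Reactants: 24 tetracyclic ether
Product: 26 C13 enol triflate (C12=C13), via potassium enolate 25 (not isolated)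
Conditions: KN(SiMe3)2 (1.05 equiv), THF, −78 °C; then PhNTf2, −78 to 0 °C
Reagents that add atoms: N-phenylbis(trifluoromethanesulfonimide), O=S(=O)(N(c1ccccc1)S(=O)(=O)C(F)(F)F)C(F)(F)F
Why: enol triflate formation from the ketone enolate, the C13 ketone being far more acidic than the lactone at C8; the position of the new double bond (C12=C13 drawn, C13=C14 equally useful) is removed again in step 17.

Step 16
Reactants: 26 C13 enol triflate
Product: 28 enone (13-acetyl; C12=C13), via ethoxydiene 27 (not isolated)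
Conditions: tributyl(1-ethoxyvinyl)stannane, Pd(PPh3)4 (5 mol%), LiCl, THF, 65 °C; then 1 M aq. HCl, rt
Reagents that add atoms: tributyl(1-ethoxyvinyl)stannane, C=C(OCC)[Sn](CCCC)(CCCC)CCCC; water, O
Why: Stille coupling of the enol triflate with an acyl anion equivalent, followed by hydrolysis of the enol ether, turns the C13 ketone into a C13 acetyl group (C16 and C17) without any strong base.

Step 17
Reactants: 28 enone
Product: 30 (13R)-acetyl compound (acetyl equatorial on ring A), via C13 epimer 29 (not isolated)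
Conditions: H2 (1 atm), 10% Pd/C, EtOAc, rt; filter; then DBU, toluene, 60 °C
Reagents that add atoms: none
Why: heterogeneous hydrogenation of the enone C=C bond followed by base equilibration of the methyl ketone, so that whichever face hydrogen adds to, epimerisation through the enol should place the acetyl group equatorial and trans to C10 across ring A, which is the (13R) configuration, while the much less acidic C8–H of the lactone is not expected to exchange.

Step 18
Reactants: 30 (13R)-acetyl compound
Product: 32 vinyl triflate (C13–C(OTf)=CH2), via lithium enolate 31 (not isolated)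
Conditions: LiN(i-Pr)2 (1.05 equiv), THF, −78 °C; then N-(5-chloropyridin-2-yl)bis(trifluoromethanesulfonimide), −78 to −40 °C
Reagents that add atoms: N-(5-chloropyridin-2-yl)bis(trifluoromethanesulfonimide), FC(F)(F)S(=O)(=O)N(c1ccc(Cl)cn1)S(=O)(=O)C(F)(F)F
Why: kinetic deprotonation of a methyl ketone should occur at the methyl group (C17) and not at the tertiary C13–H or the lactone C8–H, and the reactive pyridyl triflimide traps the enolate cold before it can equilibrate, so C13 keeps its configuration.

Step 19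
Reactants: 32 vinyl triflate
Product: 34 acrylic acid with C1–OTBS, via mixed anhydride 33 (not isolated)
Conditions: Pd(OAc)2 (5 mol%), PPh3 (10 mol%), KOAc, CO (1 atm), DMF, 50 °C; then H2O
Reagents that add atoms: carbon monoxide, [C-]#[O+]; water, O
Why: palladium-catalysed hydroxycarbonylation of the 1,1-disubstituted vinyl triflate should give the 2-substituted acrylic acid (C15) under weakly basic conditions that the lactone and the silyl ether tolerate.

Step 20
Reactants: 34 acrylic acid with C1–OTBS
Product: 35 (1R)-C1 alcohol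
Conditions: HF·pyridine, THF, 0 to 40 °C
Reagents that add atoms: none
Why: fluoride desilylation under acidic, non-basic conditions should free the hindered C1 alcohol without opening the lactone or adding to the acrylic acid.

Step 21
Reactants: 35 (1R)-C1 alcohol
Product: 36 CNP0268721.2
Conditions: Dess–Martin periodinane, CH2Cl2, rt
Reagents that add atoms: none
Why: Dess–Martin oxidation of the secondary C1 alcohol under near-neutral conditions makes the C1 ketone last, so that the beta-alkoxy ketone (C1 and C3–O) never meets a base that could open ring D by elimination.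

**Compound list**
1 | 4-methylpent-3-enoic acid | CC(C)=CCC(=O)O | starting material
2 | 1-(imidazol-1-yl)-4-methylpent-3-en-1-one | CC(C)=CCC(=O)n1ccnc1 | intermediate
3 | N-methoxy-N,4-dimethylpent-3-enamide | CC(C)=CCC(=O)N(C)OC | intermediate
4 | tert-butyldimethyl(prop-2-yn-1-yloxy)silane | C#CCO[Si](C)(C)C(C)(C)C | starting material
5 | [3-[(tert-butyldimethylsilyl)oxy]prop-1-yn-1-yl]lithium | [Li]C#CCO[Si](C)(C)C(C)(C)C | intermediate
6 | lithium alkoxide of the tetrahedral adduct of 5 and 3 | CC(C)=CCC(O[Li])(N(C)OC)C#CCO[Si](C)(C)C(C)(C)C | intermediate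
7 | 1-[(tert-butyldimethylsilyl)oxy]-7-methyloct-6-en-2-yn-4-one | CC(C)=CCC(=O)C#CCO[Si](C)(C)C(C)(C)C | intermediate
8 | (4R)-1-[(tert-butyldimethylsilyl)oxy]-7-methyloct-6-en-2-yn-4-ol | CC(C)=CC[C@@H](O)C#CCO[Si](C)(C)C(C)(C)C | intermediate
9 | (2Z,4R)-1-[(tert-butyldimethylsilyl)oxy]-7-methyl-3-(tributylstannyl)octa-2,6-dien-4-ol | CC(C)=CC[C@@H](O)/C(=C/CO[Si](C)(C)C(C)(C)C)[Sn](CCCC)(CCCC)CCCC | intermediate
10 | tributyl[(2Z,4R)-1,4-bis[(tert-butyldimethylsilyl)oxy]-7-methylocta-2,6-dien-3-yl]stannane | CC(C)=CC[C@@H](O[Si](C)(C)C(C)(C)C)/C(=C/CO[Si](C)(C)C(C)(C)C)[Sn](CCCC)(CCCC)CCCC | intermediate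
11 | (2Z,4R)-1,4-bis[(tert-butyldimethylsilyl)oxy]-3-iodo-7-methylocta-2,6-diene | CC(C)=CC[C@@H](O[Si](C)(C)C(C)(C)C)/C(I)=C/CO[Si](C)(C)C(C)(C)C | intermediate
12 | (2E)-4-[(tert-butyldimethylsilyl)oxy]-2-[(1R)-1-[(tert-butyldimethylsilyl)oxy]-4-methylpent-3-en-1-yl]but-2-en-1-ol | CC(C)=CC[C@@H](O[Si](C)(C)C(C)(C)C)/C(CO)=C/CO[Si](C)(C)C(C)(C)C | intermediate
13 | 1,4-dioxaspiro[4.5]decan-7-one | O=C1CCCC2(C1)OCCO2 | starting material
14 | lithium 1,4-dioxaspiro[4.5]dec-7-en-7-olate | [Li]OC1=CCCC2(C1)OCCO2 | intermediate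
15 | 1,4-dioxaspiro[4.5]dec-7-en-7-yl trifluoromethanesulfonate | O=S(=O)(OC1=CCCC2(C1)OCCO2)C(F)(F)F | intermediate
16 | acetic 1,4-dioxaspiro[4.5]dec-7-ene-7-carboxylic anhydride | CC(=O)OC(=O)C1=CCCC2(C1)OCCO2 | intermediate
17 | 1,4-dioxaspiro[4.5]dec-7-ene-7-carboxylic acid | O=C(O)C1=CCCC2(C1)OCCO2 | intermediate
18 | (2E)-4-(TBSO)-2-[(1R)-1-(TBSO)-4-methylpent-3-en-1-yl]but-2-en-1-yl 1,4-dioxaspiro[4.5]dec-7-ene-7-carboxylate | O=C(OC/C(=C\CO[Si](C)(C)C(C)(C)C)[C@H](O[Si](C)(C)C(C)(C)C)CC=C(C)C)C1=CCCC2(C1)OCCO2 | intermediate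
19 | (2E)-4-(TBSO)-2-[(1R)-1-(TBSO)-2-[(2R)-3,3-dimethyloxiran-2-yl]ethyl]but-2-en-1-yl 1,4-dioxaspiro[4.5]dec-7-ene-7-carboxylate (key-step precursor) | O=C(OC/C(=C\CO[Si](C)(C)C(C)(C)C)[C@H](O[Si](C)(C)C(C)(C)C)C[C@H]1OC1(C)C)C1=CCCC2(C1)OCCO2 | intermediate
20 | bis(titanocene chloride) species: C3 titanium alkoxide and C7=C8 titanium enolate of 21 | C12(OCCO1)CC[C@@H]3C(C2)=C(O[Ti](Cl)(C4C=CC=C4)C4C=CC=C4)OC[C@]31[C@H](O[Si](C)(C)C(C)(C)C)C[C@@H](O[Ti](Cl)(C4C=CC=C4)C4C=CC=C4)C(C)(C)[C@H]1CO[Si](C)(C)C(C)(C)C | intermediate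
21 | (1R,3R,5R,8S,9R,10S)-spirolactone: rings A, B, C; C7–O–C20 lactone; C3–OH; C1–OTBS; C6–OTBS; C13 ethylene ketal (key-step product) | C12(OCCO1)CC[C@@H]3[C@H](C2)C(=O)OC[C@]31[C@H](O[Si](C)(C)C(C)(C)C)C[C@@H](O)C(C)(C)[C@H]1CO[Si](C)(C)C(C)(C)C | intermediate
22 | keto diol: C13 ketone, C3–OH, C6–OH, C1–OTBS | O=C1CC[C@@H]3[C@H](C1)C(=O)OC[C@]31[C@H](O[Si](C)(C)C(C)(C)C)C[C@@H](O)C(C)(C)[C@H]1CO | intermediate
23 | C6 trifluoromethanesulfonate of 22 | O=C1CC[C@@H]3[C@H](C1)C(=O)OC[C@]31[C@H](O[Si](C)(C)C(C)(C)C)C[C@@H](O)C(C)(C)[C@H]1COS(=O)(=O)C(F)(F)F | intermediate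
24 | tetracyclic ether: ring D closed (C3–O–C6), C13 ketone, C1–OTBS | O=C1CC[C@@H]3[C@H](C1)C(=O)OC[C@]31[C@H](O[Si](C)(C)C(C)(C)C)C[C@H]4OC[C@@H]1C4(C)C | intermediate
25 | potassium C12=C13 enolate of 24 | [K]OC1=CC[C@@H]3[C@H](C1)C(=O)OC[C@]31[C@H](O[Si](C)(C)C(C)(C)C)C[C@H]4OC[C@@H]1C4(C)C | intermediate
26 | C13 enol triflate (C12=C13) | O=S(=O)(OC1=CC[C@@H]3[C@H](C1)C(=O)OC[C@]31[C@H](O[Si](C)(C)C(C)(C)C)C[C@H]4OC[C@@H]1C4(C)C)C(F)(F)F | intermediate
27 | 13-(1-ethoxyvinyl) diene | C=C(OCC)C1=CC[C@@H]3[C@H](C1)C(=O)OC[C@]31[C@H](O[Si](C)(C)C(C)(C)C)C[C@H]4OC[C@@H]1C4(C)C | intermediate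
28 | enone: 13-acetyl, C12=C13 | CC(=O)C1=CC[C@@H]3[C@H](C1)C(=O)OC[C@]31[C@H](O[Si](C)(C)C(C)(C)C)C[C@H]4OC[C@@H]1C4(C)C | intermediate
29 | (13S)-acetyl epimer (acetyl axial, cis to C7) | CC(=O)[C@H]1CC[C@@H]3[C@H](C1)C(=O)OC[C@]31[C@H](O[Si](C)(C)C(C)(C)C)C[C@H]4OC[C@@H]1C4(C)C | intermediate
30 | (13R)-acetyl compound (acetyl equatorial) | CC(=O)[C@@H]1CC[C@@H]3[C@H](C1)C(=O)OC[C@]31[C@H](O[Si](C)(C)C(C)(C)C)C[C@H]4OC[C@@H]1C4(C)C | intermediate
31 | lithium C16=C17 enolate of 30 | C=C(O[Li])[C@@H]1CC[C@@H]3[C@H](C1)C(=O)OC[C@]31[C@H](O[Si](C)(C)C(C)(C)C)C[C@H]4OC[C@@H]1C4(C)C | intermediate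
32 | vinyl triflate: C13–C(OTf)=CH2 | C=C(OS(=O)(=O)C(F)(F)F)[C@@H]1CC[C@@H]3[C@H](C1)C(=O)OC[C@]31[C@H](O[Si](C)(C)C(C)(C)C)C[C@H]4OC[C@@H]1C4(C)C | intermediate
33 | mixed acetic anhydride of 34 | C=C(C(=O)OC(C)=O)[C@@H]1CC[C@@H]3[C@H](C1)C(=O)OC[C@]31[C@H](O[Si](C)(C)C(C)(C)C)C[C@H]4OC[C@@H]1C4(C)C | intermediate
34 | acrylic acid with C1–OTBS | C=C(C(=O)O)[C@@H]1CC[C@@H]3[C@H](C1)C(=O)OC[C@]31[C@H](O[Si](C)(C)C(C)(C)C)C[C@H]4OC[C@@H]1C4(C)C | intermediate
35 | (1R)-C1 alcohol | C=C(C(=O)O)[C@@H]1CC[C@@H]3[C@H](C1)C(=O)OC[C@]31[C@H](O)C[C@H]4OC[C@@H]1C4(C)C | intermediate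
36 | CNP0268721.2 | C=C(C(=O)O)[C@@H]1CC[C@@H]2[C@H](C1)C(=O)OC[C@]21C(=O)C[C@H]2OC[C@@H]1C2(C)C | target

**Step count and risks**
Total steps: 21. Longest linear sequence: 19 (steps 1–7 and 10–21).

Step 12 (ring B closure through the ester tether). What may go wrong: the C10 radical is quenched by titanium (hydrogen abstraction to an alkene, or reduction) before the ester reaches its reactive rotamer, or ring B closes on the wrong enoate face.

Step 14 (ring D closure). What may go wrong: slow displacement, because ring C has to flip into the chair with C3–O and C6 axial, and competing triflation of the C3 hydroxyl followed by rearrangement next to the quaternary C4. The fallback sets out from 22 and comes back at 24, and makes the C–O bond by hemiacetal formation and hydride transfer instead of a displacement at C6. TEMPO (cat.) and PhI(OAc)2 (1.1 equiv) would oxidise only the primary C6 alcohol, and the aldehyde would be held by the C3 hydroxyl as bridged lactol F1. Et3SiH and BF3·OEt2 in CH2Cl2 at −78 °C would reduce the derived oxocarbenium ion to ether 24.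

Step 18 (kinetic enol triflate). What may go wrong: unselective enolisation at the tertiary C13–H or at the lactone C8–H, with epimerisation at either centre. The fallback sets out from 30 and comes back at 34, and avoids any enolate. Takai–Lombardo methylenation (Zn, CH2Br2, TiCl4, THF) of the acetyl group would give isopropenyl compound F2. SeO2 (cat.) with t-BuOOH would oxidise the allylic methyl group, MnO2 completing the oxidation to 2-substituted acrolein F3. Pinnick oxidation (NaClO2, NaH2PO4, 2-methyl-2-butene) would then give acid 34.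

**Further compounds**
F1 | step 14 | bridged lactol (24 with C6 as CH–OH) | O=C1CC[C@@H]3[C@H](C1)C(=O)OC[C@]31[C@H](O[Si](C)(C)C(C)(C)C)C[C@H]4OC(O)[C@@H]1C4(C)C
F2 | step 18 | 13-isopropenyl compound | C=C(C)[C@@H]1CC[C@@H]3[C@H](C1)C(=O)OC[C@]31[C@H](O[Si](C)(C)C(C)(C)C)C[C@H]4OC[C@@H]1C4(C)C
F3 | step 18 | 2-substituted acrolein (C15 aldehyde) | C=C(C=O)[C@@H]1CC[C@@H]3[C@H](C1)C(=O)OC[C@]31[C@H](O[Si](C)(C)C(C)(C)C)C[C@H]4OC[C@@H]1C4(C)C
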